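**Plan**

Numbering: cyclopentane C1 (quaternary, bears aryl and CH3), C2 (CH–CH3), C3 (=CHBr), C4, C5. Ring A is the arene.
Retrosynthesis: remove the ring A bromine and cut C3=CHBr back to a C3 ketone. Re-bond C5 to the phenol oxygen, then cut C1–C5, C2–C3 and C3–C4 together as a (2+2+1) cycloaddition. Last, cut O–C5 (ynol ether from trichloroethylene) and aryl–C1 (Suzuki–Miyaura coupling).
Enabling feature: the phenol oxygen sits on the ring A carbon ortho to the one that carries C1. O–C(ar)–C(ar)–C1 is therefore a built-in four-atom tether that can hold C5 as an aryl ynol ether opposite a C1=C2 alkene. The cis relation of aryl and C2-methyl on the five-membered ring corresponds to the Z geometry of a 2-arylbut-2-ene.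
Forward: ring A is bought, and the Z-butenyl group and then the ethynyl ether are attached. A temporary dihydrofuran ring and the cyclopentenone ring close together in the key step. The dihydrofuran is then opened reductively at C5–O, and the two bromine-bearing groups come last.
Stereochemistry: the C1/C2 relative configuration comes from suprafacial addition to the Z alkene, and the absolute configuration from the chiral bisphosphine on rhodium. The E geometry at C3 comes from the steric bias of C2 in the Wittig step, and C2 is kept away from equilibrating base or acid once it is set.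

Key step: step 5

Assumption: the sense of induction of BINAP on this substrate class cannot be read from precedent. The route is written for whichever antipode gives the (1R,8bR) enone of the key step, and correlation with the target shows which one that is.

**Step 1**
Reactants: 1 2-bromo-5-methylphenol
Product: 3 (2-hydroxy-4-methylphenyl)boronic acid, via lithium 2-lithio-5-methylphenolate 2 (not isolated)
Conditions: n-BuLi (2.2 equiv), Et2O, 0 °C to rt; B(Oi-Pr)3, −78 °C to rt; 1 M HCl
Reagents that add atoms: triisopropyl borate, CC(C)OB(OC(C)C)OC(C)C; water, O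
Why: Deprotonation followed by bromine–lithium exchange on the phenoxide gives the O,C-dilithiated arene 2, whose carbanion is trapped by the borate (halogen–metal exchange and electrophilic borylation), so no phenol protecting group and no later acidic deprotection beside an acid-labile Z styrene are needed.

**Step 2**
Reactants: 3 (2-hydroxy-4-methylphenyl)boronic acid; 4 (Z)-2-bromobut-2-ene
Product: 5 2-[(2Z)-but-2-en-2-yl]-5-methylphenol
Conditions: Pd(PPh3)4 (5 mol %), K2CO3, DME/H2O, 80 °C, sealed tube
Reagents that add atoms: (Z)-2-bromobut-2-ene 4, C/C=C(Br)/C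
Why: Suzuki–Miyaura coupling of an alkenyl bromide keeps the configuration at the sp2 carbon through oxidative addition and reductive elimination, so the aryl group takes the place of bromine on the same side as the C3 methyl group of 4 and gives the Z alkene that later encodes the C1/C2 relation, the free phenol being tolerated as its phenoxide.

**Step 3**
Reactants: 5 2-[(2Z)-but-2-en-2-yl]-5-methylphenol; 6 trichloroethylene
Product: 8 1-[(2Z)-but-2-en-2-yl]-2-{[(E)-1,2-dichloroethenyl]oxy}-4-methylbenzene, via dichloroacetylene 7 (not isolated)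
Conditions: Cl2C=CHCl (1.5 equiv), K2CO3, DMF, 70 °C, closed vessel
Reagents that add atoms: trichloroethylene 6, ClC=C(Cl)Cl
Why: Elimination–addition O-vinylation, in which carbonate strips HCl from 6 to give 7 and the phenoxide adds to it in the anti sense, is a standard entry to aryl E-1,2-dichlorovinyl ethers and leaves the unactivated Z alkene alone.

**Step 4**
Reactants: 8 1-[(2Z)-but-2-en-2-yl]-2-{[(E)-1,2-dichloroethenyl]oxy}-4-methylbenzene
Product: 11 1-[(2Z)-but-2-en-2-yl]-2-(ethynyloxy)-4-methylbenzene, via chloroethynyl ether 9 (not isolated), via lithium acetylide 10 (not isolated)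
Conditions: n-BuLi (2.2 equiv), Et2O, −78 to −40 °C; H2O, −78 °C; used at once
Reagents that add atoms: none
Why: Dehydrochlorination to 9 and chlorine–lithium exchange to 10 with two equivalents of n-BuLi is the standard ynol ether synthesis from dichlorovinyl ethers, an aryl ynol ether has no β-hydrogen for retro-ene loss of ketene, and the cold neutral quench with immediate use guards against hydration.

**Step 5**
Reactants: 11 1-[(2Z)-but-2-en-2-yl]-2-(ethynyloxy)-4-methylbenzene; 12 carbon monoxide
Product: 13 (1R,8bR)-1,6,8b-trimethyl-1,8b-dihydro-2H-cyclopenta[b][1]benzofuran-2-one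
Conditions: [Rh(CO)2Cl]2 (5 mol %), BINAP (11 mol %, the enantiomer that gives the 1R,8bR configuration), AgOTf (11 mol %), THF, rt, AgCl filtered off; then 11, 4 Å MS, CO/Ar 1:9 (1 atm), 90 °C, pressure tube
Reagents that add atoms: carbon monoxide 12, [C-]#[O+]
Why: Proposed new method: a cationic BINAP complex of monovalent rhodium binds the alkyne and the alkene of 11, oxidative cyclisation joins C5 to C1 and leaves a rhodacyclopentene of trivalent rhodium bonded to C4 and C2, and CO insertion followed by reductive elimination makes C3–C4 and C2–C3. The closest known reaction type is the intramolecular Pauson–Khand reaction of 1,6-enynes, established for ynol ethers with Co2(CO)8 and in enantioselective form with [Rh(CO)2Cl]2, BINAP and AgOTf, but never with the ether oxygen inside the tether together with a trisubstituted styrene that ends as a quaternary carbon. The dihydrofuran ring closes in the 5-exo mode with respect to both the alkene and the alkyne at the oxidative cyclisation stage, and the cyclopentenone ring closes last, by reductive elimination from the six-membered acylrhodacycle. C1 and C2 (positions 8b and 1 of 13) arise from one suprafacial addition across C1=C2, so the Z geometry of 11 puts aryl and C2-methyl cis, and the absolute sense depends only on which alkene face the chiral pocket of the ligand lets approach the metal. The step needs regiocontrol, which the four-atom O–C(ar)–C(ar)–C1 tether enforces by leaving C3 as the only place for CO, and chemoselectivity over hydration, oligomerisation, vinylidene formation and cationic 6-endo cycloisomerisation of the electron-rich alkyne, which the rigid ortho-phenylene tether, the allylic strain that turns the alkene face toward the alkyne, the removal of silver salts and water and the low CO pressure are meant to secure. Enone 13 should crystallise, so its enantiomeric purity can be raised before it is carried on.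

**Step 6**
Reactants: 13 (1R,8bR)-1,6,8b-trimethyl-1,8b-dihydro-2H-cyclopenta[b][1]benzofuran-2-one
Product: 17 (2R,3R)-3-(2-hydroxy-4-methylphenyl)-2,3-dimethylcyclopentan-1-one, via tricyclic lithium enolate 14 (not isolated), via enone lithium phenoxide 15 (not isolated), via dilithium enolate phenoxide 16 (not isolated)
Conditions: Li (4.5 equiv), t-BuOH (2 equiv), NH3(l)/THF, −78 °C; solid NH4Cl
Reagents that add atoms: none
Why: Dissolving-metal reduction of a β-aryloxy enone gives, after two electrons and a proton, enolate 14, which expels the C5 phenoxide (E1cB), and the enone 15 so formed is reduced again to the C3–C4 enolate 16, which shields C2–H from base until the fast NH4Cl quench, so both stereocentres pass through untouched.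

**Step 7**
Reactants: 17 (2R,3R)-3-(2-hydroxy-4-methylphenyl)-2,3-dimethylcyclopentan-1-one
Product: 18 (2R,3R)-3-(5-bromo-2-hydroxy-4-methylphenyl)-2,3-dimethylcyclopentan-1-one
Conditions: NBS (1.0 equiv), MeCN, −20 to 0 °C
Reagents that add atoms: N-bromosuccinimide, O=C1CCC(=O)N1Br
Why: In this electrophilic aromatic bromination the free hydroxyl group directs NBS to its para position, which is also ortho to the ring methyl group, the only other activated site lies crowded between OH and CH3, and the acid-free medium gives the ketone no chance to enolise at C2.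

**Step 8**
Reactants: 18 (2R,3R)-3-(5-bromo-2-hydroxy-4-methylphenyl)-2,3-dimethylcyclopentan-1-one
Product: 19 (2R,3R)-3-{5-bromo-2-[(tert-butyldimethylsilyl)oxy]-4-methylphenyl}-2,3-dimethylcyclopentan-1-one
Conditions: TBSCl, imidazole, DMF, rt
Reagents that add atoms: tert-butyldimethylsilyl chloride, CC(C)(C)[Si](C)(C)Cl
Why: Imidazole-promoted silyl ether formation masks the acidic phenol before the ylide step, and imidazole is too weak a base to touch C2–H.

**Step 9**
Reactants: 19 (2R,3R)-3-{5-bromo-2-[(tert-butyldimethylsilyl)oxy]-4-methylphenyl}-2,3-dimethylcyclopentan-1-one; 20 (bromomethyl)triphenylphosphonium bromide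
Product: 22 tert-butyl{4-bromo-2-[(1R,2R,3E)-3-(bromomethylidene)-1,2-dimethylcyclopentyl]-5-methylphenoxy}dimethylsilane, via bromomethylidene ylide 21 (not isolated)
Conditions: 20 (5 equiv), NaN(SiMe3)2 (4.8 equiv), THF, −60 °C; then 19, −60 °C to rt
Reagents that add atoms: (bromomethyl)triphenylphosphonium bromide 20, BrC[P+](c1ccccc1)(c1ccccc1)c1ccccc1.[Br-]
Why: Wittig bromomethylenation with an excess of ylide 21 preformed at low temperature is known to turn α-branched, epimerisable bicyclic ketones such as trans-hydrindan-4-ones into E bromomethylidene compounds without loss of the α-centre, and here the C2 methine next to quaternary C1 likewise steers bromine to the C4 side.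

**Step 10**
Reactants: 22 tert-butyl{4-bromo-2-[(1R,2R,3E)-3-(bromomethylidene)-1,2-dimethylcyclopentyl]-5-methylphenoxy}dimethylsilane
Product: 23 4-bromo-2-[(1R,2R,3E)-3-(bromomethylidene)-1,2-dimethylcyclopentyl]-5-methylphenol
Conditions: Bu4NF, AcOH, THF, 0 °C
Reagents that add atoms: none
Why: Fluoride-induced cleavage of the aryl silyl ether, buffered with acetic acid, avoids the strong protic acid that could cyclise the phenol onto the alkene, and no centre in 22 is base-labile any more.

**Compound list**

1 | 2-bromo-5-methylphenol | Cc1ccc(Br)c(O)c1 | starting material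
2 | lithium 2-lithio-5-methylphenolate | [Li]c1ccc(C)cc1O[Li] | intermediate
3 | (2-hydroxy-4-methylphenyl)boronic acid | Cc1ccc(B(O)O)c(O)c1 | intermediate
4 | (Z)-2-bromobut-2-ene | C/C=C(Br)/C | starting material
5 | 2-[(2Z)-but-2-en-2-yl]-5-methylphenol | Cc1ccc(/C(C)=C\C)c(O)c1 | intermediate
6 | trichloroethylene | ClC=C(Cl)Cl | starting material
7 | dichloroacetylene | ClC#CCl | intermediate
8 | 1-[(2Z)-but-2-en-2-yl]-2-{[(E)-1,2-dichloroethenyl]oxy}-4-methylbenzene | Cc1ccc(/C(C)=C\C)c(O/C(Cl)=C\Cl)c1 | intermediate
9 | 1-[(2Z)-but-2-en-2-yl]-2-[(chloroethynyl)oxy]-4-methylbenzene | ClC#COc1cc(C)ccc1/C(C)=C\C | intermediate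
10 | lithium acetylide of 11, {2-[(2Z)-but-2-en-2-yl]-5-methylphenoxy}ethynyllithium | [Li]C#COc1cc(C)ccc1/C(C)=C\C | intermediate
11 | 1-[(2Z)-but-2-en-2-yl]-2-(ethynyloxy)-4-methylbenzene | C#COc1cc(C)ccc1/C(C)=C\C | intermediate
12 | carbon monoxide | [C-]#[O+] | starting material
13 | (1R,8bR)-1,6,8b-trimethyl-1,8b-dihydro-2H-cyclopenta[b][1]benzofuran-2-one | Cc1ccc2c(c1)OC1=CC(=O)[C@H](C)[C@]21C | intermediate
14 | lithium (1R,3aR,8bR)-1,6,8b-trimethyl-3a,8b-dihydro-1H-cyclopenta[b][1]benzofuran-2-olate | Cc1ccc2c(c1)O[C@@H]1C=C(O[Li])[C@H](C)[C@]21C | intermediate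
15 | lithium 2-[(1R,5R)-1,5-dimethyl-4-oxocyclopent-2-en-1-yl]-5-methylphenolate | Cc1ccc([C@]2(C)C=CC(=O)[C@@H]2C)c(O[Li])c1 | intermediate
16 | lithium 2-[(1R,2R)-3-(lithiooxy)-1,2-dimethylcyclopent-3-en-1-yl]-5-methylphenolate | Cc1ccc([C@]2(C)CC=C(O[Li])[C@@H]2C)c(O[Li])c1 | intermediate
17 | (2R,3R)-3-(2-hydroxy-4-methylphenyl)-2,3-dimethylcyclopentan-1-one | Cc1ccc([C@]2(C)CCC(=O)[C@@H]2C)c(O)c1 | intermediate
18 | (2R,3R)-3-(5-bromo-2-hydroxy-4-methylphenyl)-2,3-dimethylcyclopentan-1-one | Cc1cc(O)c([C@]2(C)CCC(=O)[C@@H]2C)cc1Br | intermediate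
19 | (2R,3R)-3-{5-bromo-2-[(tert-butyldimethylsilyl)oxy]-4-methylphenyl}-2,3-dimethylcyclopentan-1-one | Cc1cc(O[Si](C)(C)C(C)(C)C)c([C@]2(C)CCC(=O)[C@@H]2C)cc1Br | intermediate
20 | (bromomethyl)triphenylphosphonium bromide | BrC[P+](c1ccccc1)(c1ccccc1)c1ccccc1.[Br-] | starting material
21 | (bromomethylidene)triphenylphosphorane | BrC=P(c1ccccc1)(c1ccccc1)c1ccccc1 | intermediate
22 | tert-butyl{4-bromo-2-[(1R,2R,3E)-3-(bromomethylidene)-1,2-dimethylcyclopentyl]-5-methylphenoxy}dimethylsilane | Cc1cc(O[Si](C)(C)C(C)(C)C)c([C@]2(C)CC/C(=C\Br)[C@@H]2C)cc1Br | intermediate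
23 | 4-bromo-2-[(1R,2R,3E)-3-(bromomethylidene)-1,2-dimethylcyclopentyl]-5-methylphenol | Cc1cc(O)c([C@]2(C)CC/C(=C\Br)[C@@H]2C)cc1Br | target

Total steps: 10. Longest linear sequence: 10 steps, from 1 to 23.

**Steps most likely to fail**

**Step 5** (the step beyond known chemistry). Oxidative cyclisation at the trisubstituted alkene may be so slow that hydration, oligomerisation or cycloisomerisation of the ynol ether outruns the cycloaddition. The ligand may also discriminate poorly between the two alkene faces.

The fallback gives up the cycloaddition and builds C1 by conjugate addition. It sets out from 1 and returns at 17.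
- Phenol 1 is benzylated (BnBr, K2CO3, DMF) to 2-(benzyloxy)-1-bromo-4-methylbenzene F1.
- Bromine–lithium exchange (n-BuLi, THF, −78 °C), B(Oi-Pr)3 and acidic work-up give [2-(benzyloxy)-4-methylphenyl]boronic acid F2.
- Enantioselective conjugate addition of F2 to 3-methylcyclopent-2-en-1-one follows (Pd(OCOCF3)2, the t-Bu-pyridine-oxazoline antipode that gives the R ketone, NH4PF6, H2O, ClCH2CH2Cl, 60 °C). This reaction type is known for ortho-substituted arylboronic acids. It sets C1 in (3R)-3-[2-(benzyloxy)-4-methylphenyl]-3-methylcyclopentan-1-one F3.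
- Dehydrogenation with IBX can run only toward the C4–C5 side, because C1 carries no hydrogen. It gives (4S)-4-[2-(benzyloxy)-4-methylphenyl]-4-methylcyclopent-2-en-1-one F4.
- C2 is now the sole enolisable position, so LiN(i-Pr)2 and then MeI methylate there. Attack is expected anti to the aryl group, giving (4R,5S)-4-[2-(benzyloxy)-4-methylphenyl]-4,5-dimethylcyclopent-2-en-1-one F5.
- Renewed deprotonation and kinetic protonation follow, with 2,6-di-tert-butyl-4-methylphenol approaching from the face remote from the aryl group. This inverts C2 to (4R,5R)-4-[2-(benzyloxy)-4-methylphenyl]-4,5-dimethylcyclopent-2-en-1-one F6.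
- H2 over Pd/C in EtOAc then saturates C4=C5 and removes the benzyl group under neutral conditions to give 17.

**Step 9.** The basic ylide may enolise the cyclopentanone, which would stall conversion and epimerise C2 toward the more stable trans aryl/methyl series. The ylide may also disproportionate, or the E preference may be eroded.

The fallback replaces the basic olefination and installs the bromine afterwards. It sets out from 19 and returns at 22.
- Non-basic methylenation (Zn, CH2Br2, TiCl4, THF/CH2Cl2, 0 °C to rt) gives tert-butyl{4-bromo-2-[(1R,2S)-1,2-dimethyl-3-methylidenecyclopentyl]-5-methylphenoxy}dimethylsilane F7.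
- Addition of Br2 (CH2Cl2, −78 °C) to the only nucleophilic alkene gives tert-butyl{4-bromo-2-[(1R,2R)-3-bromo-3-(bromomethyl)-1,2-dimethylcyclopentyl]-5-methylphenoxy}dimethylsilane F8. Either C3 epimer serves.
- DBU in toluene removes the acidified CH2Br hydrogen together with the tertiary bromide. The remaining bromine settles on the side away from C2, which gives 22.

**Step 6.** The ketone may be over-reduced to the alcohol, ring A may undergo Birch reduction before C5–O is broken, or proton exchange during the quench may epimerise C2.

The fallback separates the cascade into neutral and mildly basic operations. It sets out from 13 and returns at 17.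
- Hydrogenation (H2, Pd/C, EtOAc) from the convex face gives cis-fused (1R,3aR,8bR)-1,6,8b-trimethyl-1,3,3a,8b-tetrahydro-2H-cyclopenta[b][1]benzofuran-2-one F9.
- DBU (CH2Cl2, 0 °C) deprotonates the accessible C4 methylene and opens the dihydrofuran by retro-oxa-Michael elimination. This gives (4R,5R)-4-(2-hydroxy-4-methylphenyl)-4,5-dimethylcyclopent-2-en-1-one F10.
- A second hydrogenation over Pd/C gives 17.

**Further compounds**

F1 | step 5 | 2-(benzyloxy)-1-bromo-4-methylbenzene | Cc1ccc(Br)c(OCc2ccccc2)c1
F2 | step 5 | [2-(benzyloxy)-4-methylphenyl]boronic acid | Cc1ccc(B(O)O)c(OCc2ccccc2)c1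
F3 | step 5 | (3R)-3-[2-(benzyloxy)-4-methylphenyl]-3-methylcyclopentan-1-one | Cc1ccc([C@]2(C)CCC(=O)C2)c(OCc2ccccc2)c1
F4 | step 5 | (4S)-4-[2-(benzyloxy)-4-methylphenyl]-4-methylcyclopent-2-en-1-one | Cc1ccc([C@]2(C)C=CC(=O)C2)c(OCc2ccccc2)c1
F5 | step 5 | (4R,5S)-4-[2-(benzyloxy)-4-methylphenyl]-4,5-dimethylcyclopent-2-en-1-one | Cc1ccc([C@]2(C)C=CC(=O)[C@H]2C)c(OCc2ccccc2)c1
F6 | step 5 | (4R,5R)-4-[2-(benzyloxy)-4-methylphenyl]-4,5-dimethylcyclopent-2-en-1-one | Cc1ccc([C@]2(C)C=CC(=O)[C@@H]2C)c(OCc2ccccc2)c1
F7 | step 9 | tert-butyl{4-bromo-2-[(1R,2S)-1,2-dimethyl-3-methylidenecyclopentyl]-5-methylphenoxy}dimethylsilane | Cc1cc(O[Si](C)(C)C(C)(C)C)c([C@]2(C)CCC(=C)[C@@H]2C)cc1Br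
F8 | step 9 | tert-butyl{4-bromo-2-[(1R,2R)-3-bromo-3-(bromomethyl)-1,2-dimethylcyclopentyl]-5-methylphenoxy}dimethylsilane, C3 not defined | Cc1cc(O[Si](C)(C)C(C)(C)C)c([C@]2(C)CCC(Br)(CBr)[C@@H]2C)cc1Br
F9 | step 6 | (1R,3aR,8bR)-1,6,8b-trimethyl-1,3,3a,8b-tetrahydro-2H-cyclopenta[b][1]benzofuran-2-one | Cc1ccc2c(c1)O[C@@H]1CC(=O)[C@H](C)[C@]21C
F10 | step 6 | (4R,5R)-4-(2-hydroxy-4-methylphenyl)-4,5-dimethylcyclopent-2-en-1-one | Cc1ccc([C@]2(C)C=CC(=O)[C@@H]2C)c(O)c1
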